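**Assumptions.** (i) The 4α-CH2OH (C18, equatorial) and the normal-series 5α-H, 9α-H, 10β-Me decalin were read from the SMILES, and they match the A/B rings of rosin acids. (ii) The C13 configuration of pimaric acid is irrelevant because C13 becomes sp2 in Step 6, and C9 stays at its thermodynamic equatorial-side-chain configuration.

## Retrosynthetic overview
1. The target is disconnected by an intermolecular [4+2] between the C5=C6 alkene of flavonyl-methoxybenzoquinone **14** and the labdane 12E,14-diene **9**. This forms the last ring (the cyclohexene) and sets C12, the quaternary Cq and C2'-H.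
2. Quinone **14** comes from oxidative demethylative dearomatization (CAN) of the 2',4',5'-trimethoxyflavone **13**. **13** is made by Claisen–Schmidt condensation and I2/DMSO cyclization (the chromone ring) from phloroacetophenone **10** and 2,4,5-trimethoxybenzaldehyde **11**.
3. Diene **9** comes from pimaric acid **1**, whose A/B rings already carry C4, C5 and C10. Ring C is cleaved at C8=C14, C8 becomes the exocyclic methylene, C7 is oxidized, and decarboxylative desaturation reveals the 12E,14-diene.
4. Ring order: A/B come from **1**, ring C is opened, the chromone ring forms in Step 10, the quinone ring is unmasked in Step 11, and the cyclohexene forms last (Step 12).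

## Route

**Step 1**
Reactants: **1** pimaric acid (pimara-8(14),15-dien-18-oic acid)
Product: **2** methyl pimarate
Conditions: MeI, K2CO3, DMF, rt
Reagents that add atoms: MeI (CI)
Why: Carboxylate O-alkylation differentiates the C18 acid from the acid generated in Step 3. No stereocentre changes.

**Step 2**
Reactants: **2**
Product: **3** methyl 8-oxo-8,14-seco-pimar-15-en-14-al-18-oate (ring C opened: C8 ketone, C14 aldehyde on quaternary C13)
Conditions: O3 (1.0 equiv, titrated), CH2Cl2/MeOH 4:1, −78 °C; then Me2S, −78 °C to rt
Reagents that add atoms: ozone ([O-][O+]=O)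
Why: Ozonolysis attacks the electron-rich trisubstituted C8=C14 alkene much faster than the vinyl group on the neopentyl C13, and Me2S reduces the ozonide to the keto-aldehyde. C4, C5, C9 and C10 are untouched.

**Step 3**
Reactants: **3**
Product: **4** methyl 8-oxo-8,14-seco-pimar-15-en-14-oic acid 18-oate
Conditions: NaClO2, NaH2PO4, 2-methyl-2-butene, t-BuOH/H2O, rt
Reagents that add atoms: sodium chlorite (O=Cl[O-].[Na+])
Why: Pinnick oxidation converts the aldehyde chemoselectively to the acid, and the alkene scavenger protects the vinyl group from HOCl.

**Step 4**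
Reactants: **4**
Product: **5** methyl 8,14-seco-pimara-8(17),15-dien-14-oic acid 18-oate (C8=CH2)
Conditions: Ph3P+CH3 Br−, KOt-Bu (4 equiv), toluene/THF, reflux
Reagents that add atoms: methylenetriphenylphosphorane (C=P(c1ccccc1)(c1ccccc1)c1ccccc1)
Why: Wittig methylenation of the hindered C8 ketone installs C17. The extra equivalent of ylide covers the carboxylate, and the equatorial C9 side chain is thermodynamically preferred if it epimerizes.

**Step 5**
Reactants: **5**
Product: **6** 7-oxo derivative of **5** (cross-conjugated α-methylene ketone at C7/C8)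
Conditions: CrO3, 3,5-dimethylpyrazole, CH2Cl2, −20 °C to 0 °C
Reagents that add atoms: chromium trioxide (O=[Cr](=O)=O)
Why: Salmond-type allylic oxidation occurs at C7, the only unhindered allylic methylene (the vinyl group has no allylic H). Carrying C7 at the ketone level keeps it safe from Pb(IV) in Step 6 and lets Step 7 set the stereochemistry.

**Step 6**
Reactants: **6**
Product: **7** methyl 7-oxo-labda-8(17),12E,14-trien-18-oate
Conditions: Pb(OAc)4 (1.5 equiv), Cu(OAc)2 (0.1 equiv), pyridine, benzene, 80 °C; E/Z separated on AgNO3-SiO2
Reagents that add atoms: none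
Why: Kochi oxidative decarboxylation of the β,γ-unsaturated tertiary acid gives a tertiary allylic radical, which Cu(II) oxidizes to the cation or organocopper. Zaitsev loss of the C12 proton gives the conjugated C12=C13 diene (E major), and C14 is lost as CO2. Cu(II) oxidation is much faster than any radical addition to the enone.

**Step 7**
Reactants: **7**
Product: **8** methyl 7β-hydroxy-labda-8(17),12E,14-trien-18-oate
Conditions: NaBH4, CeCl3·7H2O, MeOH/CH2Cl2, −78 °C to −20 °C
Reagents that add atoms: none (only H added)
Why: Luche 1,2-reduction of the enone. Small hydride attacks C7 axially from the α-face, which is unhindered because the C10 methyl is on the β-face. This sets the equatorial 7β-OH, and the diene and ester are untouched.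

**Step 8**
Reactants: **8**
Product: **9** labda-8(17),12E,14-triene-7β,18-diol
Conditions: LiAlH4, THF, 0 °C to 65 °C
Reagents that add atoms: none (only H added)
Why: Reduction of the hindered equatorial methyl ester gives the 4α-CH2OH, with no change at C4. The diene, exocyclic alkene and allylic alcohol survive.

**Step 9**
Reactants: **10** 2,4,6-trihydroxyacetophenone; **11** 2,4,5-trimethoxybenzaldehyde
Product: **12** (E)-2',4',6'-trihydroxy-2,4,5-trimethoxychalcone
Conditions: 50% aq KOH, EtOH, rt, 72 h; then HCl
Reagents that add atoms: none (KOH is catalytic and leaves as water)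
Why: Claisen–Schmidt aldol condensation, which gives the E-enone after dehydration.

**Step 10**
Reactants: **12**
Product: **13** 5,7-dihydroxy-2',4',5'-trimethoxyflavone
Conditions: I2 (0.1 equiv), DMSO, 130 °C
Reagents that add atoms: none
Why: Oxa-Michael cyclization to the flavanone followed by I2/DMSO dehydrogenation (the standard chrysin-type flavone synthesis) builds the chromone with the free 5,7-diol needed in the target.

**Step 11**
Reactants: **13**
Product: **14** 2-(5,7-dihydroxy-4-oxochromen-2-yl)-5-methoxy-1,4-benzoquinone
Conditions: CAN (2.5 equiv), MeCN/H2O 4:1, 0 °C, 10 min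
Reagents that add atoms: water (O)
Why: The only para-dimethoxy pair in ring B (2',5') undergoes two-electron oxidative demethylation (dearomatization), leaving the 4'-OMe as the quinone vinylogous-ester OMe. This puts OMe and the flavonyl group para, as in the target. The chelated 5-OH and the electron-poor A-ring phenols are far less oxidizable than the trimethoxyarene.

**Step 12**
Reactants: **9** (1.0 equiv) and **14** (2 equiv)
Product: **15** Dichrostachine A
Conditions: CH2Cl2/MeCN 1:1, BHT (cat.), 14 kbar, 25 °C, 72 h
Reagents that add atoms: none
Why: Diels–Alder cycloaddition onto the C5=C6 alkene, the only one not deactivated by the vinylogous-ester OMe. Suprafacial addition to the cis-enedione fixes the cis ring fusion (flavonyl and H on the same face).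
Proposed new method: The reaction is asynchronous. The unhindered C15 terminus bonds first to the most electrophilic, unsubstituted C6 (conjugated through C5 to the chromone C4=O), then C12 closes onto C5 to form the quaternary centre. Pressure (negative ΔV‡) overcomes the steric cost of the adjacent quaternary/tertiary centres and avoids acid-labile allylic alcohols and phenols. The closest known reaction is the high-pressure Diels–Alder of 2-substituted 5-methoxybenzoquinones with 1,2-disubstituted dienes.
Stereochemistry: The C12 configuration (C11 cis to the flavonyl) requires the flavonyl-endo/ring-carbonyl-exo approach with the E-diene, which is the main selectivity risk. Facial selectivity relative to the decalin comes only from remote 1,3-induction via C11. The C12/Cq diastereomers are expected to form as a mixture, and the desired one is separated by HPLC and assigned by NOE.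

## Compound list
1 | pimaric acid | `C=C[C@@]1(C)C=C2CC[C@H]3[C@](C)(C(=O)O)CCC[C@]3(C)[C@H]2CC1` | starting material
2 | methyl pimarate | `C=C[C@@]1(C)C=C2CC[C@H]3[C@](C)(C(=O)OC)CCC[C@]3(C)[C@H]2CC1` | intermediate
3 | 8-oxo-14-al seco ester | `O=C1CC[C@H]2[C@](C)(C(=O)OC)CCC[C@]2(C)[C@H]1CC[C@@](C)(C=C)C=O` | intermediate
4 | 8-oxo-14-oic acid seco ester | `O=C1CC[C@H]2[C@](C)(C(=O)OC)CCC[C@]2(C)[C@H]1CC[C@@](C)(C=C)C(=O)O` | intermediate
5 | 8(17)-ene acid ester | `C=C1CC[C@H]2[C@](C)(C(=O)OC)CCC[C@]2(C)[C@H]1CC[C@@](C)(C=C)C(=O)O` | intermediate
6 | 7-oxo-8(17)-ene acid ester | `C=C1C(=O)C[C@H]2[C@](C)(C(=O)OC)CCC[C@]2(C)[C@H]1CC[C@@](C)(C=C)C(=O)O` | intermediate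
7 | methyl 7-oxo-labda-8(17),12E,14-trien-18-oate | `C=C1C(=O)C[C@H]2[C@](C)(C(=O)OC)CCC[C@]2(C)[C@H]1C/C=C(C)/C=C` | intermediate
8 | methyl 7β-hydroxy-labda-8(17),12E,14-trien-18-oate | `C=C1[C@@H](O)C[C@H]2[C@](C)(C(=O)OC)CCC[C@]2(C)[C@H]1C/C=C(C)/C=C` | intermediate
9 | labda-8(17),12E,14-triene-7β,18-diol | `C=C1[C@@H](O)C[C@H]2[C@](C)(CO)CCC[C@]2(C)[C@H]1C/C=C(C)/C=C` | intermediate
10 | 2,4,6-trihydroxyacetophenone | `CC(=O)c1c(O)cc(O)cc1O` | starting material
11 | 2,4,5-trimethoxybenzaldehyde | `O=Cc1cc(OC)c(OC)cc1OC` | starting material
12 | (E)-2',4',6'-trihydroxy-2,4,5-trimethoxychalcone | `O=C(/C=C/c1cc(OC)c(OC)cc1OC)c1c(O)cc(O)cc1O` | intermediate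
13 | 5,7-dihydroxy-2',4',5'-trimethoxyflavone | `COc1cc(OC)c(cc1OC)-c1cc(=O)c2c(O)cc(O)cc2o1` | intermediate
14 | 2-(5,7-dihydroxy-4-oxochromen-2-yl)-5-methoxy-1,4-benzoquinone | `COC1=CC(=O)C(c2cc(=O)c3c(O)cc(O)cc3o2)=CC1=O` | intermediate
15 | Dichrostachine A | `C=C1[C@@H](O)C[C@H]2[C@](C)(CO)CCC[C@]2(C)[C@H]1C[C@@H]1C(C)=CC[C@H]2C(=O)C(OC)=CC(=O)[C@@]12c1cc(=O)c2c(O)cc(O)cc2o1` | target

## Totals
Total steps: 12. Longest linear sequence: 9 (Steps 1–8, then Step 12).

## Three steps most likely to fail
1. **Step 12 (high-pressure Diels–Alder).** The regiochemistry, the C12 epimer ratio and the facial selectivity are all uncertain.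
   Fallback: a stepwise ionic annulation. Protect **9** as its bis-TBS ether. Add it to **14** with Me2AlCl at −78 °C so that C15 adds to C6, let the allyl cation close onto the aluminium enolate at C5, then remove the silyl groups with HF·pyridine.
2. **Step 6 (Kochi desaturation).** The E/Z ratio and the 13(16),14 regioisomer are uncertain, and Pb(IV) may react with the enone.
   Fallback: go through the sclareol-type alcohol. Baeyer–Villiger oxidation of aldehyde **3** (mCPBA) gives the C13 formate, which is cleaved with K2CO3/MeOH to the tertiary allylic alcohol. Carry that through the Wittig (Step 4 chemistry), C7 oxidation and Luche steps, then dehydrate with Martin sulfurane and reduce the ester.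
3. **Step 5 (Cr(VI) allylic oxidation at C7).** Over-oxidation or oxidation at the wrong allylic position is possible.
   Fallback: change the C7 oxygenation strategy. Treat the C8 ketone of **4** with LDA and Davis oxaziridine to give the 7α-hydroxy ketone, then do the Wittig methylenation. Invert C7 with Mitsunobu (p-nitrobenzoic acid) to the 7β-ester, and remove it with the final LiAlH4 reduction.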